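**Assumptions.** The SMILES gives no descriptor for the hindered C3–C6 biaryl axis, so the target is taken as stereochemically unspecified (racemic if the axis is stable). 5,7-Dimethoxy-2-(4-methoxyphenyl)-4H-chromen-4-one and 1-[4-(benzyloxy)phenyl]ethan-1-one are taken as purchasable. "Unit 1" is the C3-linked flavone with the two methyl ethers; "unit 2" is the C6-linked apigenin unit.

**Route in one sentence.** Ring A of unit 2 is built in one operation by benzannulation of a pyranonyl ketene (from diazoketone 15) with a flavone that carries a siloxyalkyne at C3 (8).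

## Structural features

The target (C32H22O10) is a biflavone of two 5,7,4'-trioxygenated 2-aryl-4H-chromen-4-one units: unit 1 has methyl ethers at O7 and O4' and a free, chelated 5-OH, and unit 2 is a fully free apigenin unit. The units are joined by one C–C bond from C3 of ring C of unit 1 to C6 of ring A of unit 2. That bond is a biaryl axis with four ortho substituents (C4=O and the C2 aryl ring on one side, the C5 and C7 hydroxyls on the other); there is no stereocentre. Ring A of unit 2 is a pentasubstituted phloroglucinol ring (C4a acyl, C5–OH, C6–chromonyl, C7–OH, C8a–O1, H only at C8), and C6 and C8 of a preformed 5,7-dioxygenated flavone are almost equally nucleophilic. A 5-hydroxyflavone can open and reclose its pyranone under strong acid, exchanging a 6- for an 8-substituent (Wessely–Moser rearrangement), and γ-pyranones are opened by hydroxide. Two methyl ethers must survive while four phenols end up free, so unit 2 and O5 of unit 1 need groups that leave without touching the methoxy groups at C7 and C4' of unit 1. The real difficulty is the hindered C3–C6 bond together with the 6-versus-8 regiochemistry. The key step exploits that in ring A of unit 2 the biaryl carbon C6 lies between the oxygen-bearing C5 and C7, followed by C8–H and the fusion atoms C8a and C4a, which is exactly the pattern a ketene–oxygenated alkyne benzannulation on a pyranone produces.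

## Logic of the disconnections

**21 ⇒ 20.** The O–CH2Ph bond at O4' of unit 2 and the O–CH3 bond at O5 of unit 1 are cut. Both are the only ether bonds that a chelating Lewis acid attacks at low temperature, so one operation ends the synthesis. The forward step must leave the two non-chelated methyl ethers and the pyranone rings untouched.

**20 ⇒ 19.** The O–Si bond at O7 of unit 2 is cut. The silyl group is the residue of the alkyne oxygen and is the only group labile to fluoride. The forward step needs buffered fluoride so that the phenoxide is not left in strong base.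

**19 ⇒ 8 + 15 (key).** Ring A of unit 2 is taken apart: C4a–C5, C5–C6 and C7–C8 are cut and C8 is shifted from C8a back onto C5. C6 and C7 become the two alkyne carbons of 8, C5 and C8 the diazoacetyl carbons of 15, and C4a and C8a stay in the pyranone of 15. The biflavone becomes one flavone and one monocyclic pyranone, the tetra-ortho biaryl bond becomes an sp2–sp bond, and the 6/8 question disappears because the mechanism places every substituent. The forward step demands clean ketene generation in the presence of 8, a regioselective [2+2] cycloaddition at a shielded alkyne, and an electrocyclic cascade that tolerates two chromone carbonyls.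

**8 ⇒ 5.** The C(sp)–O bond is cut, leading back to a terminal alkyne. The forward oxidation of the acetylide must not attack the chromone.

**5 ⇒ 4 ⇒ 3.** The C–Si bond and then the C3–C(sp) bond are cut; a coupling at C3 with a two-carbon alkyne is unhindered. The forward step needs only a reactive C3–I bond.

**3 ⇒ 1.** The C3–I bond is cut. The forward step must iodinate C3 and not the electron-rich ring A, which calls for the C3 carbanion 2 and not an electrophilic iodination.

**15 ⇒ 13.** The bond between the acyl carbon and the diazomethyl carbon is cut, leading to a carboxylic acid activated as 14. The forward step must acylate diazomethane without cycloaddition to the pyranone.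

**13 ⇒ 12 ⇒ 10.** The ester C–O bond, the ring O1–C2 bond and the C–C bond to the oxalyl carbon are cut, leading through the open chain 11 to a 1,3-diketone and an oxalate. The forward step needs acylation at the terminal methyl and mild cyclodehydration.

**10 ⇒ 9.** The C–C bond between the acetyl carbon and the methylene is cut (Claisen condensation), reaching the commercial ketone.

## Other disconnections considered

**Alternative 1:** The first idea is to cut the C3–C6 biaryl bond and couple 3 with the 6-boronate A1 of a protected apigenin (Suzuki–Miyaura) to give A2. The coupling must join two di-ortho-substituted carbons, one on an electron-poor iodochromone and one on a 2,6-dioxygenated arylboron species that is prone to protodeboronation. A1 also requires a C6-selective functionalisation of a preformed flavone whose C8 is nearly as reactive. The chosen plan never presses two hindered sp2 carbons together and obtains the 6-linkage from the mechanism.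

**Alternative 2:** Ring C of unit 1 is cut (O1–C2 and C2–C3) back to the deoxybenzoin A3, whose benzylic carbon is already attached to C6 of unit 2. Aroylation with 4-methoxybenzoyl chloride and base-mediated cyclodehydration (Baker–Venkataraman type) would give A4. This avoids the hindered coupling but moves the problem: A3 still needs a C6-selective C–C bond on unit 2 (for example an allyl ether rearrangement and oxidative cleavage) and an acylation of a phloroglucinol ether. The aroylation then takes place at a methylene flanked by two ortho-substituted rings, and the sequence is longer than the benzannulation route.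

**Alternative 3:** Ring C of unit 2 is cut back to the acetophenone A5 on a 2-aryl phloroglucinol, followed by aldol condensation with 4-(benzyloxy)benzaldehyde to chalcone A6 and oxidative cyclisation. The two hydroxyls ortho to the acyl group are not equivalent (one next to the chromonyl group, one next to C–H), and either can close the pyranone. The 6/8 ambiguity therefore returns in the last ring closure and can be equilibrated by acid, and A5 itself still requires the hindered aryl–chromone bond. In the chosen plan the O1–C8a bond exists before ring A does.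

Key step: step 9

## Route

**Step 1**
Reactants: 1 5,7-dimethoxy-2-(4-methoxyphenyl)-4H-chromen-4-one
Product: 3 3-iodo-5,7-dimethoxy-2-(4-methoxyphenyl)-4H-chromen-4-one, via 3-lithioflavone 2 (not isolated)
Conditions: LiN(i-Pr)2 (1.2 equiv), THF, −78 °C; then I2, −78 → 0 °C
Reagents that add atoms: iodine, II
Why: Deprotonation–iodination; C3–H is the only vinylic C–H alpha to the carbonyl and is removed by the amide base to give 2, so the iodine is fixed at C3 and not on ring A, where an electrophilic iodination would go.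

**Step 2**
Reactants: 3 3-iodo-5,7-dimethoxy-2-(4-methoxyphenyl)-4H-chromen-4-one
Product: 4 5,7-dimethoxy-2-(4-methoxyphenyl)-3-[(trimethylsilyl)ethynyl]-4H-chromen-4-one
Conditions: HC≡CSiMe3 (1.5 equiv), PdCl2(PPh3)2 (5 mol %), CuI (10 mol %), Et3N, DMF, 50 °C
Reagents that add atoms: ethynyltrimethylsilane, C#C[Si](C)(C)C
Why: Sonogashira coupling; the C3–I bond of a 3-iodochromone adds readily to zerovalent palladium and the linear alkyne is insensitive to the two ortho substituents.

**Step 3**
Reactants: 4 5,7-dimethoxy-2-(4-methoxyphenyl)-3-[(trimethylsilyl)ethynyl]-4H-chromen-4-one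
Product: 5 3-ethynyl-5,7-dimethoxy-2-(4-methoxyphenyl)-4H-chromen-4-one
Conditions: K2CO3 (0.2 equiv), MeOH/CH2Cl2, 0 → 20 °C
Reagents that add atoms: none
Why: Methanolysis of the C(sp)–Si bond; catalytic carbonate at low temperature should spare the 2-aryl-substituted pyranone.

**Step 4**
Reactants: 5 3-ethynyl-5,7-dimethoxy-2-(4-methoxyphenyl)-4H-chromen-4-one
Product: 8 5,7-dimethoxy-2-(4-methoxyphenyl)-3-({[tri(propan-2-yl)silyl]oxy}ethynyl)-4H-chromen-4-one, via lithium acetylide 6 (not isolated), via lithium ynolate 7 (not isolated)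
Conditions: LiN(SiMe3)2 (1.05 equiv), THF, −78 °C; t-BuOOLi (from t-BuOOH and LiN(SiMe3)2), −78 → 0 °C; i-Pr3SiOSO2CF3, −78 → 0 °C
Reagents that add atoms: tert-butyl hydroperoxide, CC(C)(C)OO; triisopropylsilyl trifluoromethanesulfonate, CC(C)[Si](C(C)C)(C(C)C)OS(=O)(=O)C(F)(F)F
Why: Acetylide-to-ynolate oxidation and O-silylation; acetylide 6 attacks the peroxide oxygen with loss of tert-butoxide to give ynolate 7, which the bulky silyl triflate traps on oxygen, while the non-nucleophilic amide base and low temperature keep C2 and C4=O of the chromone out of play.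

**Step 5**
Reactants: 9 1-[4-(benzyloxy)phenyl]ethan-1-one
Product: 10 1-[4-(benzyloxy)phenyl]butane-1,3-dione
Conditions: NaH (2.2 equiv), EtOAc (3 equiv), THF, reflux; aq. HCl work-up
Reagents that add atoms: ethyl acetate, CCOC(C)=O
Why: Crossed Claisen condensation; the ketone enolate is acylated by the ester and the product is drawn off as its stabilised sodium diketonate.

**Step 6**
Reactants: 10 1-[4-(benzyloxy)phenyl]butane-1,3-dione
Product: 12 methyl 6-[4-(benzyloxy)phenyl]-4-oxo-4H-pyran-2-carboxylate, via triketo ester 11 (not isolated)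
Conditions: LiN(i-Pr)2 (3 equiv), THF, −78 °C; (CO2Me)2, −78 → 0 °C; aq. HCl; then TsOH·H2O (10 mol %), toluene, 80 °C
Reagents that add atoms: dimethyl oxalate, COC(=O)C(=O)OC
Why: Claisen acylation of the 1,3-diketone dianion at its more reactive terminal carbon gives 11, and acid-catalysed cyclodehydration of this 1,3,5-tricarbonyl chain can only give the 4-pyranone in which the central carbonyl is C4.

**Step 7**
Reactants: 12 methyl 6-[4-(benzyloxy)phenyl]-4-oxo-4H-pyran-2-carboxylate
Product: 13 6-[4-(benzyloxy)phenyl]-4-oxo-4H-pyran-2-carboxylic acid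
Conditions: Me3SnOH (3 equiv), ClCH2CH2Cl, 70 °C; 1 M HCl work-up
Reagents that add atoms: trimethyltin hydroxide, C[Sn](C)(C)O
Why: Near-neutral ester cleavage by the tin hydroxide at the activated ester carbonyl; free hydroxide, which opens γ-pyranones, and strong acid, which threatens the benzyl ether, are both avoided.

**Step 8**
Reactants: 13 6-[4-(benzyloxy)phenyl]-4-oxo-4H-pyran-2-carboxylic acid
Product: 15 6-[4-(benzyloxy)phenyl]-2-(2-diazoacetyl)-4H-pyran-4-one, via acid chloride 14 (not isolated)
Conditions: (COCl)2, DMF (cat.), CH2Cl2, 0 → 20 °C; evaporate; CH2N2 (3 equiv), Et2O/THF, 0 °C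
Reagents that add atoms: diazomethane, C=[N+]=[N-]
Why: Acylation of diazomethane by acid chloride 14 (first stage of an Arndt–Eistert sequence); excess diazomethane takes up the HCl, and the short time at 0 °C should avoid dipolar cycloaddition to the pyranone.

**Step 9**
Reactants: 8 5,7-dimethoxy-2-(4-methoxyphenyl)-3-({[tri(propan-2-yl)silyl]oxy}ethynyl)-4H-chromen-4-one and 15 6-[4-(benzyloxy)phenyl]-2-(2-diazoacetyl)-4H-pyran-4-one
Product: 19 2-[4-(benzyloxy)phenyl]-6-[5,7-dimethoxy-2-(4-methoxyphenyl)-4-oxo-4H-chromen-3-yl]-5-hydroxy-7-{[tri(propan-2-yl)silyl]oxy}-4H-chromen-4-one, via pyranonylketene 16 (not isolated), via vinylcyclobutenone 17 (not isolated), via dienylketene 18 (not isolated)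
Conditions: 8 (1.3 equiv), hν (440–450 nm LEDs), ClCH2CH2Cl, 20 °C; then 80 °C
Reagents that add atoms: none
Why: Danheiser benzannulation in its diazoketone (photochemical Wolff) form, applied to a heteroaryl diazomethyl ketone. Light expels N2 from 15 and the pyranonyl group migrates to give ketene 16; the siloxyalkyne 8 is polarised so that its carbon bonded to C3 of unit 1 is nucleophilic and attacks the ketene carbonyl carbon, so the [2+2] cycloaddition gives 17 with the chromonyl group next to C=O and the silyloxy group next to the pyranonyl-bearing carbon. At 80 °C 17 opens in a conrotatory 4π process to dienylketene 18, and ring A of unit 2 is closed by 6π-electrocyclisation of 18 onto C3 of the pyranone (its C2=C3 bond is the third π component), followed by enolisation to the phenol. Three ring bonds (C4a–C5, C5–C6, C7–C8) are formed and C8–C8a comes from the Wolff shift, while the hindered C3–C6 bond is already present in 8 as an sp2–sp bond and never has to be forced. The 6-linkage needs only the normal ketene–ynol ether regiochemistry, and C8 can only be the former diazo carbon, so an 8-linked isomer cannot arise; the ketene carbonyl ends as the chelated 5-OH and the alkyne oxygen as the 7-O-silyl ether, already differentiated. No stereocentre remains (the sp3 carbon of 17 is lost on ring opening, and the axis is formed without control, as the target carries no descriptor). Chemoselectivity rests on the 450 nm light being absorbed by the diazoketone and not by the flavone chromophore, on the excess of 8 to outrun ketene dimerisation, and on the low nucleophilicity of the hydrogen-bonded 5-OH toward remaining ketene.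

**Step 10**
Reactants: 19 2-[4-(benzyloxy)phenyl]-6-[5,7-dimethoxy-2-(4-methoxyphenyl)-4-oxo-4H-chromen-3-yl]-5-hydroxy-7-{[tri(propan-2-yl)silyl]oxy}-4H-chromen-4-one
Product: 20 2-[4-(benzyloxy)phenyl]-6-[5,7-dimethoxy-2-(4-methoxyphenyl)-4-oxo-4H-chromen-3-yl]-5,7-dihydroxy-4H-chromen-4-one
Conditions: Bu4NF (1.2 equiv), AcOH (1.2 equiv), THF, 0 °C
Reagents that add atoms: none
Why: Fluoride cleavage of the aryl silyl ether; acetic acid buffers the phenoxide so that the pyranones are not exposed to base.

**Step 11**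
Reactants: 20 2-[4-(benzyloxy)phenyl]-6-[5,7-dimethoxy-2-(4-methoxyphenyl)-4-oxo-4H-chromen-3-yl]-5,7-dihydroxy-4H-chromen-4-one
Product: 21 5,7-dihydroxy-6-[5-hydroxy-7-methoxy-2-(4-methoxyphenyl)-4-oxo-4H-chromen-3-yl]-2-(4-hydroxyphenyl)-4H-chromen-4-one (target CNP0273448.0)
Conditions: BCl3 (6 equiv), C6HMe5 (5 equiv), CH2Cl2, −78 → 0 °C; aqueous work-up
Reagents that add atoms: none
Why: Lewis-acid ether cleavage; BCl3 removes the benzyl group (cation trapped by pentamethylbenzene) and, through chelation to C4=O, only the peri 5-methoxy group of unit 1, while the non-chelated 7- and 4'-methoxy groups should stay at or below 0 °C.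

## Compound list

1 | 5,7-dimethoxy-2-(4-methoxyphenyl)-4H-chromen-4-one | COc1ccc(-c2cc(=O)c3c(OC)cc(OC)cc3o2)cc1 | starting material
2 | 3-lithio-5,7-dimethoxy-2-(4-methoxyphenyl)-4H-chromen-4-one | COc1ccc(-c2oc3cc(OC)cc(OC)c3c(=O)c2[Li])cc1 | intermediate
3 | 3-iodo-5,7-dimethoxy-2-(4-methoxyphenyl)-4H-chromen-4-one | COc1ccc(-c2oc3cc(OC)cc(OC)c3c(=O)c2I)cc1 | intermediate
4 | 5,7-dimethoxy-2-(4-methoxyphenyl)-3-[(trimethylsilyl)ethynyl]-4H-chromen-4-one | COc1ccc(-c2oc3cc(OC)cc(OC)c3c(=O)c2C#C[Si](C)(C)C)cc1 | intermediate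
5 | 3-ethynyl-5,7-dimethoxy-2-(4-methoxyphenyl)-4H-chromen-4-one | COc1ccc(-c2oc3cc(OC)cc(OC)c3c(=O)c2C#C)cc1 | intermediate
6 | lithium acetylide of 5 | COc1ccc(-c2oc3cc(OC)cc(OC)c3c(=O)c2C#C[Li])cc1 | intermediate
7 | lithium 2-[5,7-dimethoxy-2-(4-methoxyphenyl)-4-oxo-4H-chromen-3-yl]ethyn-1-olate | COc1ccc(-c2oc3cc(OC)cc(OC)c3c(=O)c2C#CO[Li])cc1 | intermediate
8 | 5,7-dimethoxy-2-(4-methoxyphenyl)-3-({[tri(propan-2-yl)silyl]oxy}ethynyl)-4H-chromen-4-one | COc1ccc(-c2oc3cc(OC)cc(OC)c3c(=O)c2C#CO[Si](C(C)C)(C(C)C)C(C)C)cc1 | intermediate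
9 | 1-[4-(benzyloxy)phenyl]ethan-1-one | CC(=O)c1ccc(OCc2ccccc2)cc1 | starting material
10 | 1-[4-(benzyloxy)phenyl]butane-1,3-dione | CC(=O)CC(=O)c1ccc(OCc2ccccc2)cc1 | intermediate
11 | methyl 6-[4-(benzyloxy)phenyl]-2,4,6-trioxohexanoate | COC(=O)C(=O)CC(=O)CC(=O)c1ccc(OCc2ccccc2)cc1 | intermediate
12 | methyl 6-[4-(benzyloxy)phenyl]-4-oxo-4H-pyran-2-carboxylate | COC(=O)c1cc(=O)cc(-c2ccc(OCc3ccccc3)cc2)o1 | intermediate
13 | 6-[4-(benzyloxy)phenyl]-4-oxo-4H-pyran-2-carboxylic acid | OC(=O)c1cc(=O)cc(-c2ccc(OCc3ccccc3)cc2)o1 | intermediate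
14 | 6-[4-(benzyloxy)phenyl]-4-oxo-4H-pyran-2-carbonyl chloride | ClC(=O)c1cc(=O)cc(-c2ccc(OCc3ccccc3)cc2)o1 | intermediate
15 | 6-[4-(benzyloxy)phenyl]-2-(2-diazoacetyl)-4H-pyran-4-one | [N-]=[N+]=CC(=O)c1cc(=O)cc(-c2ccc(OCc3ccccc3)cc2)o1 | intermediate
16 | 6-[4-(benzyloxy)phenyl]-2-(2-oxoethenyl)-4H-pyran-4-one (ketene) | O=C=Cc1cc(=O)cc(-c2ccc(OCc3ccccc3)cc2)o1 | intermediate
17 | 4-{6-[4-(benzyloxy)phenyl]-4-oxo-4H-pyran-2-yl}-2-[5,7-dimethoxy-2-(4-methoxyphenyl)-4-oxo-4H-chromen-3-yl]-3-{[tri(propan-2-yl)silyl]oxy}cyclobut-2-en-1-one (racemic) | COc1ccc(-c2oc3cc(OC)cc(OC)c3c(=O)c2C2=C(O[Si](C(C)C)(C(C)C)C(C)C)C(c3cc(=O)cc(-c4ccc(OCc5ccccc5)cc4)o3)C2=O)cc1 | intermediate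
18 | 4-{6-[4-(benzyloxy)phenyl]-4-oxo-4H-pyran-2-yl}-2-[5,7-dimethoxy-2-(4-methoxyphenyl)-4-oxo-4H-chromen-3-yl]-3-{[tri(propan-2-yl)silyl]oxy}buta-1,3-dien-1-one (ketenyl carbon and pyranone cis on the C3=C4 bond) | COc1ccc(-c2oc3cc(OC)cc(OC)c3c(=O)c2C(=C=O)/C(O[Si](C(C)C)(C(C)C)C(C)C)=C\c2cc(=O)cc(-c3ccc(OCc4ccccc4)cc3)o2)cc1 | intermediate
19 | 2-[4-(benzyloxy)phenyl]-6-[5,7-dimethoxy-2-(4-methoxyphenyl)-4-oxo-4H-chromen-3-yl]-5-hydroxy-7-{[tri(propan-2-yl)silyl]oxy}-4H-chromen-4-one | COc1ccc(-c2oc3cc(OC)cc(OC)c3c(=O)c2-c2c(O[Si](C(C)C)(C(C)C)C(C)C)cc3oc(-c4ccc(OCc5ccccc5)cc4)cc(=O)c3c2O)cc1 | intermediate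
20 | 2-[4-(benzyloxy)phenyl]-6-[5,7-dimethoxy-2-(4-methoxyphenyl)-4-oxo-4H-chromen-3-yl]-5,7-dihydroxy-4H-chromen-4-one | COc1ccc(-c2oc3cc(OC)cc(OC)c3c(=O)c2-c2c(O)cc3oc(-c4ccc(OCc5ccccc5)cc4)cc(=O)c3c2O)cc1 | intermediate
21 | 5,7-dihydroxy-6-[5-hydroxy-7-methoxy-2-(4-methoxyphenyl)-4-oxo-4H-chromen-3-yl]-2-(4-hydroxyphenyl)-4H-chromen-4-one | COc1ccc(-c2oc3cc(OC)cc(O)c3c(=O)c2-c2c(O)cc3oc(-c4ccc(O)cc4)cc(=O)c3c2O)cc1 | target

## Step count and least certain steps

Total step count: 11. Longest linear sequence: 7 steps (1, 2, 3, 4, 9, 10, 11; the branch 5, 6, 7, 8, 9, 10, 11 is equally long).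

**Step 9 (key step).** The most likely failure is that the ketene is consumed by dimerisation, or by acylation of product phenol, faster than it is intercepted by the alkyne carbon shielded by the 2-aryl ring and C4=O. The cascade could also stall at the cyclobutenone stage or suffer unselective photolysis. The fallback is the biaryl cross-coupling of Alternative 1; it sets out from 3 and comes back to the route at 21. Commercial apigenin would be benzylated at the two non-chelated hydroxyls (BnBr, K2CO3, DMF) to 7-(benzyloxy)-2-[4-(benzyloxy)phenyl]-5-hydroxy-4H-chromen-4-one F1. Iodination ortho to the chelated 5-hydroxyl (PhCH2NMe3 ICl2, CaCO3, CH2Cl2/MeOH) should give 7-(benzyloxy)-2-[4-(benzyloxy)phenyl]-5-hydroxy-6-iodo-4H-chromen-4-one F2. Miyaura borylation (B2pin2, PdCl2(dppf), KOAc, dioxane, 80 °C) would give 7-(benzyloxy)-2-[4-(benzyloxy)phenyl]-5-hydroxy-6-(4,4,5,5-tetramethyl-1,3,2-dioxaborolan-2-yl)-4H-chromen-4-one F3. Suzuki–Miyaura coupling of F3 with 3 (Pd(OAc)2, SPhos, K3PO4, toluene/H2O, 90 °C) would give 7-(benzyloxy)-2-[4-(benzyloxy)phenyl]-6-[5,7-dimethoxy-2-(4-methoxyphenyl)-4-oxo-4H-chromen-3-yl]-5-hydroxy-4H-chromen-4-one F4. The conditions of step 11 would then remove both benzyl groups and the peri methyl group of F4 to give 21.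

**Step 4.** The peroxide, the acetylide or the ynolate may attack the chromone (conjugate addition at C2, epoxidation, ring opening) in competition with oxygen transfer, and the siloxyalkyne may hydrolyse during isolation. The fallback attaches a preformed ynol ether by cross-coupling; it sets out from 3 and comes back at 21. Negishi coupling of 3 with (t-BuOC≡C)ZnCl (from tert-butoxyethyne, n-BuLi and ZnCl2; Pd(PPh3)4, THF, 20 °C) would give 3-(tert-butoxyethynyl)-5,7-dimethoxy-2-(4-methoxyphenyl)-4H-chromen-4-one F5. Used in place of 8 in step 9 with 15, F5 should give 2-[4-(benzyloxy)phenyl]-7-tert-butoxy-6-[5,7-dimethoxy-2-(4-methoxyphenyl)-4-oxo-4H-chromen-3-yl]-5-hydroxy-4H-chromen-4-one F6. The conditions of step 11 would cleave the tert-butyl, benzyl and peri methyl ethers of F6 in one operation to give 21.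

**Step 11.** Selectivity between the chelated 5-methoxy group and the 7- and 4'-methoxy groups may be lost (over-demethylation), or the Lewis acid may open and reclose the 5-hydroxypyranone of unit 2 and move the linkage from C6 to C8. The fallback separates the two deprotections; it sets out from 20 and comes back at 21. Hydrogenolysis (H2, Pd/C, EtOAc/MeOH, 20 °C) would give 6-[5,7-dimethoxy-2-(4-methoxyphenyl)-4-oxo-4H-chromen-3-yl]-5,7-dihydroxy-2-(4-hydroxyphenyl)-4H-chromen-4-one F7. Chelation-controlled demethylation of F7 with MgI2·OEt2 (THF/toluene, 60 °C) would then remove only the peri methyl group to give 21.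

**Step 7.** The γ-pyranone may be opened at C2 or C6 in competition with cleavage of the ester, or the hydrolysis may stay incomplete. The fallback changes the ester so that acid and not a nucleophile releases the carboxylic acid; it sets out from 10 and comes back at 13. The sequence of step 6 run with (CO2t-Bu)2 and a mild cyclodehydration (pyridinium p-toluenesulfonate, toluene) would give tert-butyl 6-[4-(benzyloxy)phenyl]-4-oxo-4H-pyran-2-carboxylate F8, and CF3CO2H in CH2Cl2 at 0 °C would convert F8 into 13.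

## Further compounds

F1 | step 9 | 7-(benzyloxy)-2-[4-(benzyloxy)phenyl]-5-hydroxy-4H-chromen-4-one | O=c1cc(-c2ccc(OCc3ccccc3)cc2)oc2cc(OCc3ccccc3)cc(O)c12
F2 | step 9 | 7-(benzyloxy)-2-[4-(benzyloxy)phenyl]-5-hydroxy-6-iodo-4H-chromen-4-one | O=c1cc(-c2ccc(OCc3ccccc3)cc2)oc2cc(OCc3ccccc3)c(I)c(O)c12
F3 | step 9 | 7-(benzyloxy)-2-[4-(benzyloxy)phenyl]-5-hydroxy-6-(4,4,5,5-tetramethyl-1,3,2-dioxaborolan-2-yl)-4H-chromen-4-one | O=c1cc(-c2ccc(OCc3ccccc3)cc2)oc2cc(OCc3ccccc3)c(B3OC(C)(C)C(C)(C)O3)c(O)c12
F4 | step 9 | 7-(benzyloxy)-2-[4-(benzyloxy)phenyl]-6-[5,7-dimethoxy-2-(4-methoxyphenyl)-4-oxo-4H-chromen-3-yl]-5-hydroxy-4H-chromen-4-one | COc1ccc(-c2oc3cc(OC)cc(OC)c3c(=O)c2-c2c(OCc3ccccc3)cc3oc(-c4ccc(OCc5ccccc5)cc4)cc(=O)c3c2O)cc1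
F5 | step 4 | 3-(tert-butoxyethynyl)-5,7-dimethoxy-2-(4-methoxyphenyl)-4H-chromen-4-one | COc1ccc(-c2oc3cc(OC)cc(OC)c3c(=O)c2C#COC(C)(C)C)cc1
F6 | step 4 | 2-[4-(benzyloxy)phenyl]-7-tert-butoxy-6-[5,7-dimethoxy-2-(4-methoxyphenyl)-4-oxo-4H-chromen-3-yl]-5-hydroxy-4H-chromen-4-one | COc1ccc(-c2oc3cc(OC)cc(OC)c3c(=O)c2-c2c(OC(C)(C)C)cc3oc(-c4ccc(OCc5ccccc5)cc4)cc(=O)c3c2O)cc1
F7 | step 11 | 6-[5,7-dimethoxy-2-(4-methoxyphenyl)-4-oxo-4H-chromen-3-yl]-5,7-dihydroxy-2-(4-hydroxyphenyl)-4H-chromen-4-one | COc1ccc(-c2oc3cc(OC)cc(OC)c3c(=O)c2-c2c(O)cc3oc(-c4ccc(O)cc4)cc(=O)c3c2O)cc1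
F8 | step 7 | tert-butyl 6-[4-(benzyloxy)phenyl]-4-oxo-4H-pyran-2-carboxylate | CC(C)(C)OC(=O)c1cc(=O)cc(-c2ccc(OCc3ccccc3)cc2)o1
A1 | alternative 1 | 7-(benzyloxy)-2-[4-(benzyloxy)phenyl]-5-hydroxy-6-(4,4,5,5-tetramethyl-1,3,2-dioxaborolan-2-yl)-4H-chromen-4-one | O=c1cc(-c2ccc(OCc3ccccc3)cc2)oc2cc(OCc3ccccc3)c(B3OC(C)(C)C(C)(C)O3)c(O)c12
A2 | alternative 1 | 7-(benzyloxy)-2-[4-(benzyloxy)phenyl]-6-[5,7-dimethoxy-2-(4-methoxyphenyl)-4-oxo-4H-chromen-3-yl]-5-hydroxy-4H-chromen-4-one | COc1ccc(-c2oc3cc(OC)cc(OC)c3c(=O)c2-c2c(OCc3ccccc3)cc3oc(-c4ccc(OCc5ccccc5)cc4)cc(=O)c3c2O)cc1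
A3 | alternative 2 | 5,7-bis(benzyloxy)-2-[4-(benzyloxy)phenyl]-6-[2-(2-hydroxy-4,6-dimethoxyphenyl)-2-oxoethyl]-4H-chromen-4-one | COc1cc(O)c(C(=O)Cc2c(OCc3ccccc3)cc3oc(-c4ccc(OCc5ccccc5)cc4)cc(=O)c3c2OCc2ccccc2)c(OC)c1
A4 | alternative 2 | 5,7-bis(benzyloxy)-2-[4-(benzyloxy)phenyl]-6-[5,7-dimethoxy-2-(4-methoxyphenyl)-4-oxo-4H-chromen-3-yl]-4H-chromen-4-one | COc1ccc(-c2oc3cc(OC)cc(OC)c3c(=O)c2-c2c(OCc3ccccc3)cc3oc(-c4ccc(OCc5ccccc5)cc4)cc(=O)c3c2OCc2ccccc2)cc1
A5 | alternative 3 | 3-(3-acetyl-2,4,6-trihydroxyphenyl)-5,7-dimethoxy-2-(4-methoxyphenyl)-4H-chromen-4-one | COc1ccc(-c2oc3cc(OC)cc(OC)c3c(=O)c2-c2c(O)cc(O)c(C(C)=O)c2O)cc1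
A6 | alternative 3 | 3-{3-[(2E)-3-[4-(benzyloxy)phenyl]prop-2-enoyl]-2,4,6-trihydroxyphenyl}-5,7-dimethoxy-2-(4-methoxyphenyl)-4H-chromen-4-one | COc1ccc(-c2oc3cc(OC)cc(OC)c3c(=O)c2-c2c(O)cc(O)c(C(=O)/C=C/c3ccc(OCc4ccccc4)cc3)c2O)cc1
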